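**Plan**
- Cuts: the two ester C–O bonds (O3–senecioyl, O9–tigloyl), the C7–C11 bond of the isopropenyl group, and in ring A the C4–C5 and C1–C10 bonds.
- Enabling feature (eremophilane numbering): ring B (C5–C10) carries the pattern of 2-methoxy-5-methyl-1,4-benzoquinone (methyl on C5, OMe on C8, C=O on C9, one surplus C=O on C6), and C1–C4 of ring A are a 3-silyloxypenta-1,3-diene (oxygen on C3, methyl on C4).
- Forward: ring B is bought and ring A closes by an enantioselective [4+2] cycloaddition. Hydride reduction and acid then transpose the ring B carbonyls to the 9-hydroxy-6-en-8-one, the esters go on at O3 and then O9, and iodination, Stille coupling and conjugate reduction place the isopropenyl group on C7.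
- Stereochemistry: C5 comes from a chiral titanium catalyst bound in two-point fashion to O8 and O9, which also fixes the orientation. C10, C4, C9 and C7 are set by equilibration or protonation next to carbonyl groups towards the all-equatorial trans-decalin, and C3 by a thermodynamically controlled dissolving-metal reduction.

Key step: step 2

Convention: eremophilane numbering throughout; α/β refer to the usual drawing with the angular C14 methyl β; the C12 bicyclic intermediates are named as 11,12,13-trinoreremophilanes.
Assumption: a single binaphtholate enantiomer is used for the titanium catalyst; the sense of face selection on the chelated quinone is not established for this substrate, so the enantiomer that gives 5 is to be chosen by trial.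

Step 1
Reactants: 1 ethyl vinyl ketone (pent-1-en-3-one); 2 triisopropylsilyl trifluoromethanesulfonate
Product: 3 (Z)-triisopropyl(penta-1,3-dien-3-yloxy)silane
Conditions: Et3N (1.3 equiv), CH2Cl2, 0 → 23 °C
Reagents that add atoms: none
Why: Soft enolisation and O-silylation of the enone (silyl triflate/amine) should give the 2-silyloxydiene mainly as the Z enol ether (methyl cis to oxygen, trans to the vinyl group), and a minor E isomer would be a poor diene that is left behind in step 2.

Step 2
Reactants: 3 (Z)-triisopropyl(penta-1,3-dien-3-yloxy)silane; 4 2-methoxy-5-methyl-1,4-benzoquinone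
Product: 5 cis-fused adduct 8-methoxy-3-(triisopropylsilyloxy)-11,12,13-trinoreremophila-2,7-diene-6,9-dione (5β-methyl; 10β-H; 4α-methyl)
Conditions: TiCl2[1,1'-binaphthalene-2,2'-diolate] (15 mol%; from TiCl2(Oi-Pr)2 and the enantiomer of 1,1'-bi-2-naphthol that gives the required C5 configuration, 4 Å MS, filtered), CH2Cl2, −40 °C
Reagents that add atoms: none
Why: Two-point binding of the tetravalent titanium centre to the C8 methoxy oxygen and the C9 carbonyl oxygen of 4 activates the methyl-bearing C5=C10 double bond and makes C5 its electrophilic end, so a concerted, asynchronous normal-demand [4+2] cycloaddition joins the nucleophilic enol-ether terminus C4 of 3 to C5 and the vinyl terminus C1 to C10 (closest known types: chiral titanium binaphtholate-catalysed quinone Diels–Alder reactions and chelation-directed Lewis acid Diels–Alder reactions of this quinone). The six-membered ring A closes in this one suprafacial–suprafacial event through an endo transition state. C5 is set by the binaphtholate, which must leave open the Re face of the methyl-bearing quinone carbon; C10 follows from suprafacial addition (H10 cis to C14) and C4 from the Z enol-ether geometry combined with endo approach (C15 trans to C14). The step needs site selectivity (the methoxy group turns the other double bond into an unreactive enol ether), regioselectivity (the chelate; a single-point boron Lewis acid would be expected to sit on the more basic vinylogous-ester carbonyl at C6 and reverse the orientation) and face selectivity (the ligand). Only C5 has to be right here, because C4 and C10 are corrected later by enolisation.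

Step 3
Reactants: 5 cis-fused adduct
Product: 6 trans-fused 8-methoxy-3-(triisopropylsilyloxy)-11,12,13-trinoreremophila-2,7-diene-6,9-dione (5β-methyl; 10α-H; 4α-methyl)
Conditions: DBU (0.2 equiv), toluene, 23 °C
Reagents that add atoms: none
Why: Base-mediated epimerisation next to the C9 ketone should convert the kinetic cis adduct into the trans-fused dione, expected to be favoured as for the butadiene adduct of the same quinone, with the dienolate reprotonated at C10 on the α face anti to the angular C14 methyl (H10 α).

Step 4
Reactants: 6 trans-fused dione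
Product: 7 8-methoxy-3-(triisopropylsilyloxy)-11,12,13-trinoreremophila-2,7-diene-6β,9β-diol (4α-methyl; 10α-H)
Conditions: LiAlH4 (1.5 equiv), THF, −20 → 0 °C; aq. potassium sodium tartrate
Reagents that add atoms: none
Why: Hydride 1,2-reduction of the C9 ketone and of the vinylogous-ester carbonyl C6 (first half of a reductive 1,3-carbonyl transposition) should occur from the α face away from the axial C14 methyl to give the 6β,9β-diol, leaving both enol ethers intact (C6 is lost in step 6 and C9 is corrected in step 9).

Step 5
Reactants: 7 enol-ether diol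
Product: 9 6β,9β-dihydroxy-8-methoxy-11,12,13-trinoreremophil-7-en-3-one (4β-methyl; 10α-H), via 4α-methyl epimer 8 (not isolated)
Conditions: Bu4NF (1.1 equiv), THF, 0 °C; then K2CO3 (0.5 equiv), MeOH, 23 °C
Reagents that add atoms: none
Why: Fluoride desilylation of the silyl enol ether releases the C3 ketone, and carbonate-mediated epimerisation at C4 should move the C15 methyl from the axial α to the equatorial β position, the stable arrangement in 4β,5β-dimethyl-3-oxo trans-decalins such as friedelin.

Step 6
Reactants: 9 keto diol
Product: 11 3α,9β-dihydroxy-11,12,13-trinoreremophil-6-en-8-one, via enol-ether triol 10 (not isolated)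
Conditions: Li (6 equiv), NH3(l)–THF, t-BuOH (3 equiv), −78 °C; NH4Cl; then 1 M HCl, THF, 23 °C
Reagents that add atoms: water, O
Why: Dissolving-metal reduction of the C3 ketone is thermodynamically controlled and should give the equatorial 3α-alcohol (hydride reagents would be steered to the axial 3β-alcohol by the syn-axial C14 methyl), and the acidic work-up ionises the allylic C6 hydroxyl, water adds at C8 and methanol leaves, completing the 1,3-carbonyl transposition to the 9-hydroxy-6-en-8-one.

Step 7
Reactants: 11 dihydroxy enone; 12 3-methylbut-2-enoic acid (senecioic acid)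
Product: 13 9β-hydroxy-3α-(3-methylbut-2-enoyloxy)-11,12,13-trinoreremophil-6-en-8-one
Conditions: DCC (1.2 equiv), DMAP (0.1 equiv), CH2Cl2, 0 °C
Reagents that add atoms: none
Why: Steglich esterification should acylate the unhindered equatorial C3 hydroxyl selectively, because the C9 hydroxyl is pseudo-axial, syn to the C14 methyl and a hydrogen-bonded α-ketol hydroxyl of low nucleophilicity.

Step 8
Reactants: 13 3α-senecioate; 14 (E)-2-methylbut-2-enoyl chloride (tigloyl chloride)
Product: 15 3α-(3-methylbut-2-enoyloxy)-9β-[(E)-2-methylbut-2-enoyloxy]-11,12,13-trinoreremophil-6-en-8-one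
Conditions: 14 (3 equiv), pyridine (5 equiv), DMAP (0.5 equiv), CH2Cl2, 40 °C
Reagents that add atoms: none
Why: Acyl chloride esterification under nucleophilic catalysis with excess reagent and gentle heating should force the remaining hindered hydroxyl to the tiglate; any C9 epimerisation under these conditions converges in step 9.

Step 9
Reactants: 15 9β-tiglate
Product: 16 3α-(3-methylbut-2-enoyloxy)-9α-[(E)-2-methylbut-2-enoyloxy]-11,12,13-trinoreremophil-6-en-8-one
Conditions: DBU (0.3 equiv), toluene, 23 °C, argon
Reagents that add atoms: none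
Why: Base-catalysed epimerisation of the α-acyloxy ketone through its C8 enolate relieves the syn-axial interaction between the 9β-ester and the C14 methyl and should give the equatorial 9α-tiglate, as axial 2β-acyloxy-3-oxo steroids go to their 2α epimers.

Step 10
Reactants: 16 9α-tiglate enone
Product: 17 7-iodo-3α-(3-methylbut-2-enoyloxy)-9α-[(E)-2-methylbut-2-enoyloxy]-11,12,13-trinoreremophil-6-en-8-one
Conditions: I2 (2.5 equiv), pyridine–CH2Cl2 (1:1), 0 → 23 °C; aq. Na2S2O3
Reagents that add atoms: iodine, II
Why: α-Iodination of the enone by the iodine–pyridine addition–elimination sequence (pyridine adds at C6, the enolate is iodinated at C7, pyridine leaves) is established for cyclohexenones with a quaternary γ-carbon and should spare the two electron-poor ester alkenes.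

Step 11
Reactants: 17 α-iodoenone; 18 tributyl(prop-1-en-2-yl)stannane
Product: 19 3α-(3-methylbut-2-enoyloxy)-9α-[(E)-2-methylbut-2-enoyloxy]eremophila-6,11-dien-8-one
Conditions: Pd2(dba)3 (2.5 mol%), AsPh3 (20 mol%), CuI (10 mol%), NMP, 40 °C
Reagents that add atoms: none
Why: Stille coupling of the α-iodoenone under neutral, copper-assisted conditions should form the C7–C11 bond without exposing the α-acyloxy ketone or the esters to alkali.

Step 12
Reactants: 19 cross-conjugated dienone
Product: 20 3α-(3-methylbut-2-enoyloxy)-9α-[(E)-2-methylbut-2-enoyloxy]eremophil-11-en-8-one (target; 7α-isopropenyl; 10α-H)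
Conditions: [CuH(PPh3)]6 (0.4 equiv), degassed benzene, H2O (5 equiv), 23 °C; aq. NH4Cl
Reagents that add atoms: none
Why: Copper hydride conjugate reduction should deliver hydride to C6 of the enone only, and kinetic protonation of the dienolate at its α-carbon C7 by the water present keeps the C11=C12 double bond and places the isopropenyl group in the equatorial 7α position, which is also the thermodynamic one because a 7β group would be syn-axial to the C14 methyl.

**Compound list**
1 | ethyl vinyl ketone (pent-1-en-3-one) | CCC(=O)C=C | starting material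
2 | triisopropylsilyl trifluoromethanesulfonate | CC(C)[Si](OS(=O)(=O)C(F)(F)F)(C(C)C)C(C)C | starting material
3 | (Z)-triisopropyl(penta-1,3-dien-3-yloxy)silane | C=C/C(O[Si](C(C)C)(C(C)C)C(C)C)=C/C | intermediate
4 | 2-methoxy-5-methyl-1,4-benzoquinone | COC1=CC(=O)C(C)=CC1=O | starting material
5 | cis-fused 8-methoxy-3-(triisopropylsilyloxy)-11,12,13-trinoreremophila-2,7-diene-6,9-dione (5β-Me, 10β-H, 4α-Me) | COC1=CC(=O)[C@]2(C)[C@H](C)C(O[Si](C(C)C)(C(C)C)C(C)C)=CC[C@@H]2C1=O | intermediate
6 | trans-fused 8-methoxy-3-(triisopropylsilyloxy)-11,12,13-trinoreremophila-2,7-diene-6,9-dione (5β-Me, 10α-H, 4α-Me) | COC1=CC(=O)[C@]2(C)[C@H](C)C(O[Si](C(C)C)(C(C)C)C(C)C)=CC[C@H]2C1=O | intermediate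
7 | 8-methoxy-3-(triisopropylsilyloxy)-11,12,13-trinoreremophila-2,7-diene-6β,9β-diol (4α-Me, 10α-H) | COC1=C[C@@H](O)[C@]2(C)[C@H](C)C(O[Si](C(C)C)(C(C)C)C(C)C)=CC[C@H]2[C@H]1O | intermediate
8 | 6β,9β-dihydroxy-8-methoxy-11,12,13-trinoreremophil-7-en-3-one, 4α-methyl epimer | COC1=C[C@@H](O)[C@]2(C)[C@H](C)C(=O)CC[C@H]2[C@H]1O | intermediate (not isolated)
9 | 6β,9β-dihydroxy-8-methoxy-11,12,13-trinoreremophil-7-en-3-one (4β-Me, 10α-H) | COC1=C[C@@H](O)[C@]2(C)[C@@H](C)C(=O)CC[C@H]2[C@H]1O | intermediate
10 | 8-methoxy-11,12,13-trinoreremophil-7-ene-3α,6β,9β-triol | COC1=C[C@@H](O)[C@]2(C)[C@@H](C)[C@H](O)CC[C@H]2[C@H]1O | intermediate (not isolated)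
11 | 3α,9β-dihydroxy-11,12,13-trinoreremophil-6-en-8-one | O=C1C=C[C@]2(C)[C@@H](C)[C@H](O)CC[C@H]2[C@H]1O | intermediate
12 | 3-methylbut-2-enoic acid (senecioic acid) | CC(C)=CC(=O)O | starting material
13 | 9β-hydroxy-3α-(3-methylbut-2-enoyloxy)-11,12,13-trinoreremophil-6-en-8-one | O=C1C=C[C@]2(C)[C@@H](C)[C@H](OC(=O)C=C(C)C)CC[C@H]2[C@H]1O | intermediate
14 | (E)-2-methylbut-2-enoyl chloride (tigloyl chloride) | C/C=C(\C)C(=O)Cl | starting material
15 | 3α-(3-methylbut-2-enoyloxy)-9β-[(E)-2-methylbut-2-enoyloxy]-11,12,13-trinoreremophil-6-en-8-one | O=C1C=C[C@]2(C)[C@@H](C)[C@H](OC(=O)C=C(C)C)CC[C@H]2[C@H]1OC(=O)/C(C)=C/C | intermediate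
16 | 3α-(3-methylbut-2-enoyloxy)-9α-[(E)-2-methylbut-2-enoyloxy]-11,12,13-trinoreremophil-6-en-8-one | O=C1C=C[C@]2(C)[C@@H](C)[C@H](OC(=O)C=C(C)C)CC[C@H]2[C@@H]1OC(=O)/C(C)=C/C | intermediate
17 | 7-iodo-3α-(3-methylbut-2-enoyloxy)-9α-[(E)-2-methylbut-2-enoyloxy]-11,12,13-trinoreremophil-6-en-8-one | O=C1C(I)=C[C@]2(C)[C@@H](C)[C@H](OC(=O)C=C(C)C)CC[C@H]2[C@@H]1OC(=O)/C(C)=C/C | intermediate
18 | tributyl(prop-1-en-2-yl)stannane | C=C(C)[Sn](CCCC)(CCCC)CCCC | starting material
19 | 3α-(3-methylbut-2-enoyloxy)-9α-[(E)-2-methylbut-2-enoyloxy]eremophila-6,11-dien-8-one | O=C1C(C(C)=C)=C[C@]2(C)[C@@H](C)[C@H](OC(=O)C=C(C)C)CC[C@H]2[C@@H]1OC(=O)/C(C)=C/C | intermediate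
20 | 3α-(3-methylbut-2-enoyloxy)-9α-[(E)-2-methylbut-2-enoyloxy]eremophil-11-en-8-one, (3R,4R,5R,7S,9S,10R) in eremophilane numbering | C=C(C)[C@@H]1C[C@]2(C)[C@@H](C)[C@H](OC(=O)C=C(C)C)CC[C@H]2[C@H](OC(=O)/C(C)=C/C)C1=O | target

**Count**
Total: 12 steps. Longest linear sequence: 12 steps (1 to 20); 4, 12, 14 and 18 enter as purchased.

**Steps most likely to fail**

Step 2. The catalyst may bind the quinone in single-point fashion at the C6 carbonyl, which would turn the orientation round (C4 bonding to C10). The ligand may also discriminate the two quinone faces poorly, or the Lewis acid may degrade the silyl dienol ether before cycloaddition. Fallback: setting out from 3 and 4, the cycloaddition is run without any catalyst in toluene at 80–110 °C, where the unperturbed quinone reacts under control of its C9 carbonyl with the orientation needed here. This gives the racemate, that is 5 together with its mirror image, the enantiomeric cis adduct F1. The two are separated by preparative chromatography on a chiral stationary phase, and the route is rejoined at 5.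

Step 7. The acylation may fail to distinguish the two hydroxyls (bis-acylation, or attack at O9), above all if step 4 has delivered part of the equatorial 9α-alcohol. Fallback: setting out from 9, both allylic hydroxyls are capped with Et3SiCl and imidazole in DMF to give the 6β,9β-bis(triethylsilyl) ether F2. Dissolving-metal reduction (Li, NH3–THF, t-BuOH, −78 °C) then gives the 3α-alcohol F3, which has a single free hydroxyl and is esterified with 12 (DCC, DMAP) to the 3α-senecioate F4. Treatment with 1 M HCl in THF removes both silyl groups and triggers the same transposition as in step 6, returning to the route at 13.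

Step 12. The copper dienolate may be protonated at the terminal carbon C12 instead of C7, which moves the double bond into conjugation with the ketone. It may also be protonated from the face that leaves the isopropenyl group axial, or the C9 acyl group may migrate to the enolate oxygen. Fallback: setting out from 19, 1,4-hydrosilylation with Et3SiH and RhCl(PPh3)3 (2 mol%) in benzene at 50 °C gives the isolable triethylsilyl dienol ether F5, whose oxygen is capped and cannot accept the acyl group. It is then cleaved at −78 °C with Bu4NF buffered with acetic acid in THF, so that protonation at C7 is a separate, irreversible event, and the route is rejoined at 20.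

**Further compounds**
F1 | step 2 | enantiomer of 5 (cis-fused adduct, 5α-Me, 10α-H, 4β-Me) | COC1=CC(=O)[C@@]2(C)[C@@H](C)C(O[Si](C(C)C)(C(C)C)C(C)C)=CC[C@H]2C1=O
F2 | step 7 | 8-methoxy-6β,9β-bis(triethylsilyloxy)-11,12,13-trinoreremophil-7-en-3-one | COC1=C[C@@H](O[Si](CC)(CC)CC)[C@]2(C)[C@@H](C)C(=O)CC[C@H]2[C@H]1O[Si](CC)(CC)CC
F3 | step 7 | 8-methoxy-6β,9β-bis(triethylsilyloxy)-11,12,13-trinoreremophil-7-en-3α-ol | COC1=C[C@@H](O[Si](CC)(CC)CC)[C@]2(C)[C@@H](C)[C@H](O)CC[C@H]2[C@H]1O[Si](CC)(CC)CC
F4 | step 7 | 8-methoxy-6β,9β-bis(triethylsilyloxy)-11,12,13-trinoreremophil-7-en-3α-yl 3-methylbut-2-enoate | COC1=C[C@@H](O[Si](CC)(CC)CC)[C@]2(C)[C@@H](C)[C@H](OC(=O)C=C(C)C)CC[C@H]2[C@H]1O[Si](CC)(CC)CC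
F5 | step 12 | 3α-(3-methylbut-2-enoyloxy)-9α-[(E)-2-methylbut-2-enoyloxy]-8-(triethylsilyloxy)eremophila-7,11-diene | CC[Si](CC)(CC)OC1=C(C(C)=C)C[C@]2(C)[C@@H](C)[C@H](OC(=O)C=C(C)C)CC[C@H]2[C@@H]1OC(=O)/C(C)=C/C
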